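Going from −30 °C in the noon run to −10 °C in the dawn run, the highest ring reading moved from 6.00 min to 1.00 min, although the loading changed between those runs as well.

| flask | solid substrate | activator | temperature | remark | time |
|---|---|---|---|---|---|
| noon | 2.8 mM | 1.5 equiv | −30 °C | run made earlier |  |
| dawn | 4.4 mM | 1.5 equiv | −10 °C | run made earlier |  |
| east | 2.0 mM | 1.50 equiv |  | at 5 °C until 1.5 min, from then on at −25 °C | 3.0 min |
| north-east | 2.0 mM | 1.50 equiv |  | at −25 °C throughout | 2.0 min |

| run | time / min | ring / % |
|---|---|---|
| noon | 1.00 | 3 |
| noon | 1.33 | 4 |
| noon | 3.00 | 9 |
| noon | 5.00 | 15 |
| noon | 6.00 | 16 |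
| noon | 8.00 | 14 |
| noon | 12.0 | 14 |
| dawn | 0.333 | 14 |
| dawn | 0.417 | 18 |
| dawn | 0.667 | 20 |
| dawn | 1.00 | 25 |
| dawn | 2.00 | 21 |
| dawn | 3.00 | 20 |
| dawn | 4.00 | 20 |

(standard deviation of a reading: 1.5 percentage points)

- as a solid, counted per litre of solution: solid substrate
- the analysis behind the earlier runs scatters by 1.5 percentage points, standard deviation
- at the start none of the solid substrate is in solution
- what has only dissolved of solid substrate counts as not reacted

- which one finishes higher in amount of ring, in percent of the solid substrate charged ("neither" within 2 percentage points) (east / north-east / neither)
- amount of ring at the end, in percent of the solid substrate charged, east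
- amount of ring at the end, in percent of the solid substrate charged, north-east

I set the loading aside and assumed that the peak time falls by the same factor for each equal step of temperature. That placed it at 3.83 min at −25 °C and at 0.261 min at 5 °C. North-east therefore spends 0.522 peak times at its temperature, and east spends 5.75 before it is cooled. This ratio of time at a temperature to the peak time there is the stage number, a Damköhler-type number. It put north-east on the rise and east past its peak.

The noon rise was nearly straight, so I took ring in north-east as stage number times peak height. The highest noon reading of 16% gave 8.35%. Going round again with the height moved along the same temperature line, 17.9%, gave 9.33%.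

One number was not enough for east: my straight rise ends at a stage of 1, and east stood higher, at 5.75, so the rule gave no height there. Stretching the last readings, 14% and 20%, along that line gave a weak 26.1%.

The forecast was lower for east and higher for north-east than mine, at 21% and 10%, with east ahead: “East at 5 °C should peak within about 0.3 min and reach its plateau well before 1.5 min.”

The flask gave 36.6% for east and 12.2% for north-east, so east finished higher. At its change of temperature, east held 0% starting material and 0% activated form, while north-east at its end still held 14.1% activated form. Those are the sides on which the stage numbers 5.75 and 0.522 had put the two flasks. The height was the part the number did not carry: east ended 11 percentage points above my figure.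

    starting material + activator → activated form (k = 83.0 L mol⁻¹ s⁻¹, Ea = 42.0 kJ mol⁻¹)
    activated form → ring (k = 0.280 s⁻¹, Ea = 72.0 kJ mol⁻¹)
    starting material + activated form → open dimer (k = 260 L mol⁻¹ s⁻¹, Ea = 37.0 kJ mol⁻¹)
    ring ⇌ isomer of the product (K = 0.230, k = 0.0900 s⁻¹, Ea = 80.0 kJ mol⁻¹, ΔH = −46.0 kJ mol⁻¹)
    solid substrate ⇌ starting material, rate k5*(cs5 - [starting material]) while solid is left; crystals form when [starting material] > cs5 (solubility = 1.50 mM, k = 2.40 s⁻¹)
    (constants at 5 °C)

For a flask like north-east kept at −50 °C, the line gave a peak time of 36.0 min, a stage number of 0.0556 and 0.569% ring. The computed flask gave 0.140% ring, with 68.8% of the charge still starting material.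

Readings and results were computed from invented constants; noise was put on by code.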